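**Retrosynthetic overview**
1. Target ⇒ bromination ortho/para to the free OH of 2-(2,3,4,5-tetrabromo-6-methoxyphenoxy)phenol ⇒ Baeyer–Villiger oxidation and formate cleavage of the matching ortho-aryloxybenzaldehyde.
2. Diaryl ether C–O bond ⇒ SNAr of the tetrabromoguaiacol phenoxide on 2-fluorobenzaldehyde.
3. Tetrabromoguaiacol ⇒ mono-O-methylation of tetrabromocatechol ⇒ perbromination of catechol.
4. Catechol ring built de novo ⇒ cyclohexane-1,2-dione ⇒ diethyl 2,3-dioxocyclohexane-1,4-dicarboxylate ⇒ crossed Claisen condensation of diethyl adipate with diethyl oxalate (key C–C bond), then Dieckmann closure.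
5. Ring order: the six-membered carbocycle of the tetrabromo ring is formed first and aromatised; the second ring is brought in as an intact benzene ring.

Assumption: the target has no stereogenic element (it is achiral), so no stereocontrol is needed and the SMILES carry no descriptors.

**Route**

Step 1
Reactants: 1 diethyl adipate; 2 diethyl oxalate
Product: 4 diethyl 2,3-dioxocyclohexane-1,4-dicarboxylate (isolated as its bis-enol), via acyclic oxalyl adipate triester 3 (not isolated)
Conditions: NaOEt (2.2 equiv), EtOH, 0 °C → reflux (1 added to 2/NaOEt); then cold 2 M HCl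
Reagents that add atoms: none
Why: Crossed Claisen condensation in which the adipate α-enolate acylates non-enolisable diethyl oxalate (the key intermolecular C–C bond), after which the second α-carbon closes the six-membered ring by an intramolecular Claisen (Dieckmann) condensation, driven by formation of the doubly stabilised dienolate; no stereocentre is retained.

Step 2
Reactants: 4 diethyl 2,3-dioxocyclohexane-1,4-dicarboxylate
Product: 6 cyclohexane-1,2-dione, via bis-enol diacid 5 (not isolated)
Conditions: 10% aq. H2SO4, reflux, N2; continuous Et2O extraction, distillation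
Reagents that add atoms: none
Why: Acid-catalysed ester hydrolysis followed by β-keto acid decarboxylation (ketonic hydrolysis) removes both ester carbons and leaves the 1,2-dione, which is stabilised as its mono-enol.

Step 3
Reactants: 6 cyclohexane-1,2-dione
Product: 7 catechol
Conditions: I2 (20 mol%), DMSO, 80 °C
Reagents that add atoms: none
Why: Iodine-catalysed dehydrogenative aromatisation, in which α-iodination of the enolised dione and loss of HI give a dienone that tautomerises to catechol while DMSO reoxidises HI to I2.

Step 4
Reactants: 7 catechol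
Product: 8 tetrabromocatechol (3,4,5,6-tetrabromobenzene-1,2-diol)
Conditions: Br2 (4.5 equiv), AcOH, rt → 70 °C
Reagents that add atoms: bromine, BrBr
Why: Electrophilic aromatic substitution in which the two OH groups activate all four free positions, so excess bromine converges on the exhaustively brominated catechol.

Step 5
Reactants: 8 tetrabromocatechol
Product: 9 2,3,4,5-tetrabromo-6-methoxyphenol (tetrabromoguaiacol)
Conditions: NaH (1.0 equiv), DMF, 0 °C; MeI (1.0 equiv), 0 °C → rt; recovered 8 recycled
Reagents that add atoms: iodomethane, CI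
Why: Williamson ether synthesis on the monosodium catecholate, where limiting base and electrophile favour mono-O-methylation and the neutral dimethyl ether and unreacted diol are removed by base extraction and chromatography.

Step 6
Reactants: 9 2,3,4,5-tetrabromo-6-methoxyphenol; 10 2-fluorobenzaldehyde
Product: 11 2-(2,3,4,5-tetrabromo-6-methoxyphenoxy)benzaldehyde
Conditions: K2CO3 (1.5 equiv), DMAc, 140 °C, N2
Reagents that add atoms: none
Why: Nucleophilic aromatic substitution (SNAr) in which the ortho-formyl group activates fluoride for displacement by the phenoxide through a Meisenheimer intermediate, while the unactivated aryl bromides stay intact.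

Step 7
Reactants: 11 2-(2,3,4,5-tetrabromo-6-methoxyphenoxy)benzaldehyde
Product: 13 2-(2,3,4,5-tetrabromo-6-methoxyphenoxy)phenol, via aryl formate 12 (not isolated)
Conditions: mCPBA (1.5 equiv), CH2Cl2, 0 °C → reflux; then conc. HCl (cat.), MeOH, rt
Reagents that add atoms: mCPBA (3-chloroperoxybenzoic acid), OOC(=O)c1cccc(Cl)c1
Why: Baeyer–Villiger (Dakin-type) oxidation in which the aryl group bearing the ortho oxygen donor migrates in the Criegee intermediate to give the aryl formate, which is then cleaved by acid-catalysed methanolysis.

Step 8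
Reactants: 13 2-(2,3,4,5-tetrabromo-6-methoxyphenoxy)phenol
Product: 14 2,4-dibromo-6-(2,3,4,5-tetrabromo-6-methoxyphenoxy)phenol (target)
Conditions: Br2 (2.05 equiv), AcOH, rt
Reagents that add atoms: bromine, BrBr
Why: Electrophilic aromatic bromination directed by the free OH to its ortho and para positions, with the other ring fully substituted and the positions meta to OH reacting much more slowly, so two equivalents stop at the target.

**Compound list**
1 | diethyl adipate (diethyl hexanedioate) | CCOC(=O)CCCCC(=O)OCC | starting material
2 | diethyl oxalate | CCOC(=O)C(=O)OCC | starting material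
3 | diethyl 2-(2-ethoxy-2-oxoacetyl)hexanedioate (racemic, configurationally labile, present as its sodium enolate) | CCOC(=O)C(=O)C(CCCC(=O)OCC)C(=O)OCC | intermediate
4 | diethyl 2,3-dioxocyclohexane-1,4-dicarboxylate, drawn as its bis-enol tautomer diethyl 2,3-dihydroxycyclohexa-1,3-diene-1,4-dicarboxylate | CCOC(=O)C1=C(O)C(O)=C(C(=O)OCC)CC1 | intermediate
5 | 2,3-dioxocyclohexane-1,4-dicarboxylic acid, drawn as its bis-enol tautomer | OC(=O)C1=C(O)C(O)=C(C(=O)O)CC1 | intermediate
6 | cyclohexane-1,2-dione | O=C1CCCCC1=O | intermediate
7 | catechol (benzene-1,2-diol) | Oc1ccccc1O | intermediate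
8 | tetrabromocatechol (3,4,5,6-tetrabromobenzene-1,2-diol) | Oc1c(O)c(Br)c(Br)c(Br)c1Br | intermediate
9 | 2,3,4,5-tetrabromo-6-methoxyphenol | COc1c(O)c(Br)c(Br)c(Br)c1Br | intermediate
10 | 2-fluorobenzaldehyde | O=Cc1ccccc1F | starting material
11 | 2-(2,3,4,5-tetrabromo-6-methoxyphenoxy)benzaldehyde | COc1c(Br)c(Br)c(Br)c(Br)c1Oc1ccccc1C=O | intermediate
12 | 2-(2,3,4,5-tetrabromo-6-methoxyphenoxy)phenyl formate | COc1c(Br)c(Br)c(Br)c(Br)c1Oc1ccccc1OC=O | intermediate
13 | 2-(2,3,4,5-tetrabromo-6-methoxyphenoxy)phenol | COc1c(Br)c(Br)c(Br)c(Br)c1Oc1ccccc1O | intermediate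
14 | 2,4-dibromo-6-(2,3,4,5-tetrabromo-6-methoxyphenoxy)phenol | COc1c(Br)c(Br)c(Br)c(Br)c1Oc1cc(Br)cc(Br)c1O | target

**Totals**
Total step count: 8. Longest linear sequence: 8 steps (1/2 → 14).

**Three steps most likely to fail**

Step 2 (ketonic hydrolysis to the water-soluble, condensation-prone dione). The fallback sets out from 4 and comes back at 8, bypassing 6 and 7. Compound 4 is aromatised with the esters in place by α-bromination and dehydrobromination (Br2, 1.0 equiv, CHCl3, 0 °C → rt) to give diethyl 2,3-dihydroxyterephthalate F1. Saponification (aq. NaOH/EtOH, reflux, N2; then HCl) gives 2,3-dihydroxyterephthalic acid F2. Excess Br2 in aqueous AcOH at 60 °C then brominates the two free ring positions and replaces both ortho-hydroxy carboxyl groups by ipso bromodecarboxylation, giving tetrabromocatechol 8.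

Step 5 (mono- versus di-methylation of a symmetrical catechol). The fallback sets out from 8 and comes back at 9. Compound 8 is methylated exhaustively (K2CO3, excess MeI, acetone, reflux) to 1,2,3,4-tetrabromo-5,6-dimethoxybenzene F3. One methyl group is then removed by nucleophilic demethylation (LiCl, DMF, 140 °C; aq. HCl work-up). The first cleavage releases a stabilised tetrabromophenoxide, and its negative charge suppresses attack on the neighbouring methoxy group, so the reaction stops at 9.

Step 6 (SNAr of a hindered, weakly nucleophilic phenoxide on a moderately activated fluoroarene). The fallback sets out from 9 and comes back at 13, skipping 11 and step 7. Compound 9 is coupled with the much more electrophilic 1-fluoro-2-nitrobenzene (K2CO3, DMF, 90 °C) to give 1,2,3,4-tetrabromo-5-methoxy-6-(2-nitrophenoxy)benzene F4. Reduction with Fe/NH4Cl (EtOH–H2O, 80 °C), which leaves the C–Br bonds alone, gives 2-(2,3,4,5-tetrabromo-6-methoxyphenoxy)aniline F5. Diazotisation (NaNO2, aq. H2SO4, 0 °C) gives 2-(2,3,4,5-tetrabromo-6-methoxyphenoxy)benzenediazonium hydrogen sulfate F6. This is hydroxylated with Cu2O/Cu(NO3)2 in water at rt to phenol 13; Pschorr ring closure is blocked because both ortho positions of the other ring are substituted.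

**Further compounds**
F1 | step 2 | diethyl 2,3-dihydroxyterephthalate | CCOC(=O)c1ccc(C(=O)OCC)c(O)c1O
F2 | step 2 | 2,3-dihydroxyterephthalic acid | OC(=O)c1ccc(C(=O)O)c(O)c1O
F3 | step 5 | 1,2,3,4-tetrabromo-5,6-dimethoxybenzene | COc1c(OC)c(Br)c(Br)c(Br)c1Br
F4 | step 6 | 1,2,3,4-tetrabromo-5-methoxy-6-(2-nitrophenoxy)benzene | COc1c(Br)c(Br)c(Br)c(Br)c1Oc1ccccc1[N+](=O)[O-]
F5 | step 6 | 2-(2,3,4,5-tetrabromo-6-methoxyphenoxy)aniline | COc1c(Br)c(Br)c(Br)c(Br)c1Oc1ccccc1N
F6 | step 6 | 2-(2,3,4,5-tetrabromo-6-methoxyphenoxy)benzenediazonium hydrogen sulfate | COc1c(Br)c(Br)c(Br)c(Br)c1Oc1ccccc1[N+]#N.OS(=O)(=O)[O-]
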